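Numbering (eremophilane): C1–C10 decalin with C5/C10 ring fusion, CH3-15 on C4, CH3-14 on C5, isopropenyl C11–C13 on C7, C8 ketone, C9 carbinol, C3 ester carbon. Retrosynthesis cuts first the C3–O acyl bond (side-chain acid), then C7–C11 (α-iodoenone coupling) and the C6=C7 unsaturation (conjugate reduction), leaving a 3-hydroxy-9-silyloxy Δ6-8-ketone.
Enabling feature: O3 and the C8 carbonyl are 1,6-related through C4–C5–C6–C7, and ring A (C5–C6–C7–C8–C9–C10) is a cyclohexene retron. Joining O3 to C8 as a seven-membered lactone therefore makes C5=C6–C7=C8 a ring-locked (Z, s-cis) silyl ketene acetal diene, with the C9=C10 alkenylboronate carried on C3 by the C2–C1 tether.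
One intramolecular [4+2] cycloaddition then accounts for the C8–C9 and C5–C10 bonds together: rings A and B form in the same step, the lactone oxygen ends as a C3–O–C8 ketal bridge that is later opened to the C8 ketone and the free C3 hydroxyl, and the C9–B bond is oxidised to C9–OH.
Forward order: aldol (C3–C4) → methyl ketone → methylenation → but-3-enoate → ring-closing metathesis (temporary lactone ring, C5=C6) → borylation → enol silylation and cycloaddition (rings A and B) → C–B oxidation → ketal opening → isopropenyl on C7 → side-chain ester → desilylation.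
Stereochemistry: C3 and C4 from the oxazolidinone aldol; C5, C10 and C9 from the cycloaddition (the tether on C3 fixes the diene face, the ring-bound diene allows only the cis fusion, the E boronate puts boron syn to H-10 and oxidation retains it); C7 by kinetic protonation to the equatorial isomer; C4' from (R)-1,2-epoxybutane; the Z acyl group from angelic acid.
Key step: step 10

Remark: the bicyclic intermediates are named on the eremophilane skeleton; β is the face of the C5 methyl, CH3-14 and CH3-15 are β and H-10 is β (cis fusion) in all of them, and "11,12,13-trinor" means that the isopropenyl group is not yet present.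

Step 1
Reactants: 1 pent-4-yn-1-ol
Product: 3 (E)-5-iodopent-4-en-1-ol, via alkenylzirconocene chloride 2 (not isolated)
Conditions: Cp2Zr(H)Cl (2.2 equiv), THF, rt; then I2, 0 °C
Reagents that add atoms: iodine, [I][I]
Why: Hydrozirconation of the terminal alkyne is a syn anti-Markovnikov addition and iodinolysis of the C–Zr bond retains configuration, so the E iodoalkene (the later C9=C10 unit) should result, one equivalent of hydride being spent on the hydroxyl.

Step 2
Reactants: 3 (E)-5-iodopent-4-en-1-ol
Product: 4 (E)-5-iodopent-4-enal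
Conditions: TEMPO (10 mol%), PhI(OAc)2, CH2Cl2, rt
Reagents that add atoms: none
Why: Oxoammonium (TEMPO) oxidation of a primary alcohol stops at the aldehyde and does not touch the iodoalkene.

Step 3
Reactants: 4 (E)-5-iodopent-4-enal; 5 (S)-4-benzyl-3-propanoyl-1,3-oxazolidin-2-one
Product: 7 (S)-4-benzyl-3-[(2S,3R,6E)-3-hydroxy-7-iodo-2-methylhept-6-enoyl]-1,3-oxazolidin-2-one, via dibutylboron Z-enolate 6 (not isolated)
Conditions: n-Bu2BOTf, i-Pr2NEt, CH2Cl2, 0 °C; then 4, −78 to 0 °C; pH 7 buffer, MeOH, H2O2, 0 °C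
Reagents that add atoms: none
Why: Evans syn-aldol reaction: the Z boron enolate reacts through a closed chair transition state on the enolate face opposite the benzyl group, which sets C3 (carbinol) and C4 (methyl) together in the syn (2S,3R) sense.

Step 4
Reactants: 7 aldol adduct
Product: 8 (2S,3R,6E)-3-hydroxy-7-iodo-N-methoxy-N,2-dimethylhept-6-enamide
Conditions: MeNH(OMe)·HCl, AlMe3, CH2Cl2, −20 °C to rt
Reagents that add atoms: N,O-dimethylhydroxylamine hydrochloride, CNOC.Cl
Why: Aluminium-amide transamination of the imide (Weinreb amide formation) is directed to the exocyclic carbonyl by the free β-hydroxyl and leaves both stereocentres untouched.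

Step 5
Reactants: 8 Weinreb amide
Product: 9 (3S,4R,7E)-4-hydroxy-8-iodo-3-methyloct-7-en-2-one
Conditions: MeMgBr (3 equiv), THF, 0 °C
Reagents that add atoms: methylmagnesium bromide, C[Mg]Br
Why: Weinreb ketone synthesis: the chelated tetrahedral adduct holds until work-up, so addition stops at the methyl ketone (C5 with CH3-14) without enolising C4.

Step 6
Reactants: 9 methyl ketone
Product: 10 (3R,4R,6E)-7-iodo-2,3-dimethylhepta-1,6-dien-4-ol
Conditions: Zn, CH2Br2, TiCl4, THF/CH2Cl2, 0 °C to rt
Reagents that add atoms: dibromomethane, BrCBr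
Why: Lombardo (Takai-type) methylenation is non-basic, so the β-hydroxy ketone should be converted into the 1,1-disubstituted alkene without retro-aldol cleavage or epimerisation at C4.

Step 7
Reactants: 10 dienol; 11 but-3-enoic acid
Product: 12 (3R,4R,6E)-7-iodo-2,3-dimethylhepta-1,6-dien-4-yl but-3-enoate
Conditions: DCC, DMAP (5 mol%), CH2Cl2, 0 °C
Reagents that add atoms: none
Why: Steglich esterification at low temperature with little DMAP acylates O3 with the future C6–C7–C8 unit while keeping the β,γ double bond out of conjugation.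

Step 8
Reactants: 12 butenoate
Product: 13 (6R,7R)-7-[(3E)-4-iodobut-3-en-1-yl]-5,6-dimethyl-6,7-dihydrooxepin-2(3H)-one
Conditions: RuCl2(=CHPh)(H2IMes)(PCy3) (second-generation Grubbs catalyst, 5 mol%), 1,4-benzoquinone (10 mol%), toluene (2 mM), 80 °C
Reagents that add atoms: none
Why: Ring-closing metathesis between the butenoate vinyl group and the 1,1-disubstituted alkene closes the seven-membered lactone, whose ring size allows only the Z trisubstituted C5=C6 bond; the iodoalkene is a poor metathesis partner and benzoquinone suppresses double-bond migration.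

Step 9
Reactants: 13 iodoalkenyl lactone
Product: 14 (6R,7R)-5,6-dimethyl-7-[(3E)-4-(4,4,5,5-tetramethyl-1,3,2-dioxaborolan-2-yl)but-3-en-1-yl]-6,7-dihydrooxepin-2(3H)-one
Conditions: B2pin2, PdCl2(PPh3)2 (3 mol%), PPh3 (6 mol%), KOPh, toluene, 50 °C
Reagents that add atoms: bis(pinacolato)diboron, CC1(C)OB(OC1(C)C)B1OC(C)(C)C(C)(C)O1
Why: Miyaura borylation of an alkenyl iodide goes with retention of the E geometry, and the weak phenoxide base should not enolise the lactone.

Step 10
Reactants: 14 alkenylboronate lactone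
Product: 16 8β-(tert-butyldimethylsilyloxy)-3α,8α-epoxy-9β-(pinacolboryl)-11,12,13-trinor-10βH-eremophil-6-ene, via cyclic silyl ketene acetal 15 (not isolated)
Conditions: TBSCl, LiN(SiMe3)2, THF/DMPU, −78 °C; then toluene (5 mM), BHT, Et3N (1%), 110 °C, sealed tube
Reagents that add atoms: tert-butyldimethylsilyl chloride, CC(C)(C)[Si](C)(C)Cl
Why: The lactone enolate is trapped on oxygen to give the seven-membered 1-alkoxy-1-silyloxy diene C5=C6–C7=C8, which on heating should add the tethered E alkenylboronate C9=C10 in a concerted, asynchronous normal-demand [4+2] cycloaddition (C5–C10 bond leading); the closest known reaction types are intramolecular Diels–Alder reactions of vinylketene silyl acetals and the use of alkenylboronates as vinyl-alcohol dienophiles. Ring A (C5–C6=C7–C8–C9–C10) closes as the cyclohexene of the cycloaddition across the two termini of the ring-bound diene, and ring B (C10–C1–C2–C3–C4–C5) closes at the same time through the new C5–C10 bond, the two-carbon tether from C3 joining the dienophile to the diene terminus C5, so that the former lactone oxygen becomes the C3–O–C8 ketal bridge. Every new centre is controlled by the tether: C10 can reach only the diene face that carries C2 on C3 (this fixes C5 relative to C3 and C4), the ring-bound Z diene admits only the transition state with C1 exo (this fixes C10 and the cis fusion), and the E geometry of the boronate then places boron endo, syn to H-10 and to CH3-14 (this fixes C9), while C8 becomes a ketal centre that is erased in step 13. The selectivity needed is regiochemical (C10 to C5 and C9 to C8, not the reverse) and polarity matching secures it, the largest HOMO coefficient lying on C5, remote from the two oxygens on C8, and the largest LUMO coefficient on C10, β to boron, with high dilution holding back bimolecular addition.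

Step 11
Reactants: 16 boronate cycloadduct
Product: 17 8β-(tert-butyldimethylsilyloxy)-3α,8α-epoxy-11,12,13-trinor-10βH-eremophil-6-en-9β-ol
Conditions: NaBO3·4H2O, THF/H2O, rt
Reagents that add atoms: sodium perborate tetrahydrate, O.O.O.O.[Na+].[O-]OB=O
Why: Perborate oxidation of the secondary alkylboronate (1,2-shift of C9 from boron to oxygen) goes with retention, so the hydroxyl takes the 9β position set in step 10; the mild medium should leave the O-silyl ketal closed and avoid β-elimination of the β-oxygenated boronate.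

Step 12
Reactants: 17 hydroxy ketal
Product: 18 8β,9β-bis(tert-butyldimethylsilyloxy)-3α,8α-epoxy-11,12,13-trinor-10βH-eremophil-6-ene
Conditions: TBSOTf, 2,6-lutidine, CH2Cl2, −78 °C
Reagents that add atoms: tert-butyldimethylsilyl triflate, CC(C)(C)[Si](C)(C)OS(=O)(=O)C(F)(F)F
Why: Silyl triflate silylation of the hindered C9 hydroxyl at −78 °C under lutidine buffering should be faster than any Lewis-acid opening of the ketal and installs the protecting group that must last to the end.

Step 13
Reactants: 18 bis-silyl ketal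
Product: 19 9β-(tert-butyldimethylsilyloxy)-3α-hydroxy-11,12,13-trinor-10βH-eremophil-6-en-8-one
Conditions: PPTS (20 mol%), acetone/H2O (10:1), 0 °C to rt
Reagents that add atoms: none
Why: Mild acid hydrolysis of the O-silyl ketal (loss of O3 from C8, then of the silyl group from the silyloxycarbenium ion) should unveil the C8 ketone in conjugation with C6=C7 and the free C3 hydroxyl while the secondary silyl ether on C9 survives; conjugate return of O3 to C6 would need a strained 6-oxabicyclo[3.2.1]octane with an axial CH3-15 and is not expected under weak acid.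

Step 14
Reactants: 19 hydroxy enone
Product: 20 9β-(tert-butyldimethylsilyloxy)-3α-hydroxy-7-iodo-11,12,13-trinor-10βH-eremophil-6-en-8-one
Conditions: I2, pyridine, CH2Cl2, 0 °C to rt
Reagents that add atoms: iodine, [I][I]
Why: α-Iodination of the enone (pyridine-mediated addition–elimination, Johnson procedure) places iodine on C7, the only enone α-carbon.

Step 15
Reactants: 20 α-iodoenone; 21 tributyl(prop-1-en-2-yl)stannane
Product: 22 9β-(tert-butyldimethylsilyloxy)-3α-hydroxy-10βH-eremophila-6,11-dien-8-one
Conditions: Pd2(dba)3 (2.5 mol%), AsPh3 (10 mol%), NMP, rt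
Reagents that add atoms: none
Why: Stille coupling of the α-iodoenone under ligand-accelerated, base-free conditions joins C7 to C11, and the neutral medium spares the hydroxy-enone.

Step 16
Reactants: 22 cross-conjugated dienone
Product: 23 9β-(tert-butyldimethylsilyloxy)-3α-hydroxy-7αH,10βH-eremophil-11-en-8-one
Conditions: [(Ph3P)CuH]6 (0.5 equiv), H2O (5 equiv), THF/benzene, rt
Reagents that add atoms: none
Why: Conjugate reduction with the copper hydride (only C6 is activated, the C11=C12 bond being cross-conjugated) gives a copper dienolate that water should protonate kinetically at C7; C7 is set in this protonation, and axial delivery on the α face should give the equatorial β-isopropenyl group, which is also the more stable arrangement of the cis-decalin.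

Step 17
Reactants: 24 (R)-2-ethyloxirane
Product: 25 (R)-pent-1-en-3-ol
Conditions: Me3S+ I− (3 equiv), n-BuLi (3 equiv), THF, −10 °C to rt
Reagents that add atoms: trimethylsulfonium iodide, C[S+](C)C.[I-]
Why: Corey–Chaykovsky-type epoxide homologation: the sulfonium ylide opens the epoxide at CH2 and a second equivalent eliminates dimethyl sulfide, giving the allylic alcohol with the carbinol centre (later C4') untouched and R.

Step 18
Reactants: 25 (R)-pent-1-en-3-ol; 26 angelic acid
Product: 28 (R)-pent-1-en-3-yl (Z)-2-methylbut-2-enoate, via angelic trichlorobenzoic anhydride 27 (not isolated)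
Conditions: 2,4,6-trichlorobenzoyl chloride, Et3N, toluene, rt; then 25, toluene, 75 °C (no DMAP)
Reagents that add atoms: none
Why: Yamaguchi-type mixed-anhydride acylation run without DMAP should acylate the alcohol on oxygen (retention at carbon) without nucleophile-induced Z-to-E isomerisation of the angelate.

Step 19
Reactants: 28 allylic angelate; 29 acrylic acid
Product: 30 (2E,4R)-4-{[(2Z)-2-methylbut-2-enoyl]oxy}hex-2-enoic acid
Conditions: RuCl2(=CH-C6H4-2-OiPr)(H2IMes) (second-generation Hoveyda–Grubbs catalyst, 5 mol%), CH2Cl2, 40 °C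
Reagents that add atoms: none
Why: Olefin cross-metathesis of the terminal alkene with acrylic acid should give the E enoic acid under thermodynamic control, the trisubstituted electron-poor angelate alkene not taking part.

Step 20
Reactants: 23 hydroxy ketone; 30 side-chain acid
Product: 32 9β-(tert-butyldimethylsilyloxy)-7αH,10βH-eremophil-11-en-8-on-3α-yl (2E,4R)-4-{[(2Z)-2-methylbut-2-enoyl]oxy}hex-2-enoate, via enoic trichlorobenzoic anhydride 31 (not isolated)
Conditions: 2,4,6-trichlorobenzoyl chloride, Et3N, THF, rt; then 23, DMAP, toluene, rt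
Reagents that add atoms: none
Why: Yamaguchi esterification acylates the equatorial C3 hydroxyl (the C9 oxygen is silylated), and no stereocentre takes part.

Step 21
Reactants: 32 silyl-protected ester
Product: 33 3α-{(2E,4R)-4-[(2Z)-2-methylbut-2-enoyloxy]hex-2-enoyloxy}-9β-hydroxy-7αH,10βH-eremophil-11-en-8-one [(3R,4R,5R,7R,9R,10S)]
Conditions: HF·pyridine, pyridine, THF, 0 °C to rt
Reagents that add atoms: none
Why: Buffered fluoride cleavage of the secondary silyl ether frees the C9 hydroxyl without touching the two esters, the conjugated enoate or the epimerisable C7 and C9 centres next to the ketone.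

Compound list
1 | pent-4-yn-1-ol | C#CCCCO | starting material
2 | (E)-alkenylzirconocene chloride of 1, hydroxyl bound as zirconium alkoxide (not isolated) | Cl[Zr](OCCC/C=C/[Zr](Cl)(C1C=CC=C1)C1C=CC=C1)(C1C=CC=C1)C1C=CC=C1 | intermediate
3 | (E)-5-iodopent-4-en-1-ol | OCCC/C=C/I | intermediate
4 | (E)-5-iodopent-4-enal | O=CCC/C=C/I | intermediate
5 | (S)-4-benzyl-3-propanoyl-1,3-oxazolidin-2-one | CCC(=O)N1[C@@H](Cc2ccccc2)COC1=O | starting material
6 | dibutylboron Z-enolate of 5 (not isolated) | C/C=C(\OB(CCCC)CCCC)N1[C@@H](Cc2ccccc2)COC1=O | intermediate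
7 | (S)-4-benzyl-3-[(2S,3R,6E)-3-hydroxy-7-iodo-2-methylhept-6-enoyl]-1,3-oxazolidin-2-one | I/C=C/CC[C@@H](O)[C@H](C)C(=O)N1[C@@H](Cc2ccccc2)COC1=O | intermediate
8 | (2S,3R,6E)-3-hydroxy-7-iodo-N-methoxy-N,2-dimethylhept-6-enamide | I/C=C/CC[C@@H](O)[C@H](C)C(=O)N(C)OC | intermediate
9 | (3S,4R,7E)-4-hydroxy-8-iodo-3-methyloct-7-en-2-one | I/C=C/CC[C@@H](O)[C@H](C)C(C)=O | intermediate
10 | (3R,4R,6E)-7-iodo-2,3-dimethylhepta-1,6-dien-4-ol | I/C=C/CC[C@@H](O)[C@H](C)C(C)=C | intermediate
11 | but-3-enoic acid | C=CCC(=O)O | starting material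
12 | (3R,4R,6E)-7-iodo-2,3-dimethylhepta-1,6-dien-4-yl but-3-enoate | I/C=C/CC[C@@H](OC(=O)CC=C)[C@H](C)C(C)=C | intermediate
13 | (6R,7R)-7-[(3E)-4-iodobut-3-en-1-yl]-5,6-dimethyl-6,7-dihydrooxepin-2(3H)-one | I/C=C/CC[C@H]1OC(=O)C/C=C(C)\[C@H]1C | intermediate
14 | (6R,7R)-5,6-dimethyl-7-[(3E)-4-(4,4,5,5-tetramethyl-1,3,2-dioxaborolan-2-yl)but-3-en-1-yl]-6,7-dihydrooxepin-2(3H)-one | CC1(C)OB(/C=C/CC[C@H]2OC(=O)C/C=C(C)\[C@H]2C)OC1(C)C | intermediate
15 | tert-butyl({(6R,7R)-5,6-dimethyl-7-[(3E)-4-(pinacolboryl)but-3-en-1-yl]-6,7-dihydrooxepin-2-yl}oxy)dimethylsilane, the cyclic silyl ketene acetal (not isolated) | CC1(C)OB(/C=C/CC[C@H]2OC(O[Si](C)(C)C(C)(C)C)=C/C=C(C)\[C@H]2C)OC1(C)C | intermediate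
16 | 8β-(tert-butyldimethylsilyloxy)-3α,8α-epoxy-9β-(pinacolboryl)-11,12,13-trinor-10βH-eremophil-6-ene (cis-fused Δ6-octalin, O bridge from C3 to C8 on the α face) | C1=C[C@@]2(C)[C@H](CC[C@@H](O3)[C@@H]2C)[C@@H](B4OC(C)(C)C(C)(C)O4)[C@@]13O[Si](C)(C)C(C)(C)C | intermediate
17 | 8β-(tert-butyldimethylsilyloxy)-3α,8α-epoxy-11,12,13-trinor-10βH-eremophil-6-en-9β-ol | C1=C[C@@]2(C)[C@H](CC[C@@H](O3)[C@@H]2C)[C@@H](O)[C@@]13O[Si](C)(C)C(C)(C)C | intermediate
18 | 8β,9β-bis(tert-butyldimethylsilyloxy)-3α,8α-epoxy-11,12,13-trinor-10βH-eremophil-6-ene | C1=C[C@@]2(C)[C@H](CC[C@@H](O3)[C@@H]2C)[C@@H](O[Si](C)(C)C(C)(C)C)[C@@]13O[Si](C)(C)C(C)(C)C | intermediate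
19 | 9β-(tert-butyldimethylsilyloxy)-3α-hydroxy-11,12,13-trinor-10βH-eremophil-6-en-8-one | C1=C[C@@]2(C)[C@H](CC[C@@H](O)[C@@H]2C)[C@@H](O[Si](C)(C)C(C)(C)C)C1=O | intermediate
20 | 9β-(tert-butyldimethylsilyloxy)-3α-hydroxy-7-iodo-11,12,13-trinor-10βH-eremophil-6-en-8-one | IC1=C[C@@]2(C)[C@H](CC[C@@H](O)[C@@H]2C)[C@@H](O[Si](C)(C)C(C)(C)C)C1=O | intermediate
21 | tributyl(prop-1-en-2-yl)stannane | CCCC[Sn](CCCC)(CCCC)C(C)=C | starting material
22 | 9β-(tert-butyldimethylsilyloxy)-3α-hydroxy-10βH-eremophila-6,11-dien-8-one | C=C(C)C1=C[C@@]2(C)[C@H](CC[C@@H](O)[C@@H]2C)[C@@H](O[Si](C)(C)C(C)(C)C)C1=O | intermediate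
23 | 9β-(tert-butyldimethylsilyloxy)-3α-hydroxy-7αH,10βH-eremophil-11-en-8-one (7β-isopropenyl) | C=C(C)[C@H]1C[C@@]2(C)[C@H](CC[C@@H](O)[C@@H]2C)[C@@H](O[Si](C)(C)C(C)(C)C)C1=O | intermediate
24 | (R)-2-ethyloxirane ((R)-1,2-epoxybutane) | CC[C@@H]1CO1 | starting material
25 | (R)-pent-1-en-3-ol | C=C[C@@H](CC)O | intermediate
26 | angelic acid, (Z)-2-methylbut-2-enoic acid | C/C=C(/C)C(=O)O | starting material
27 | (Z)-2-methylbut-2-enoic 2,4,6-trichlorobenzoic anhydride (not isolated) | C/C=C(/C)C(=O)OC(=O)c1c(Cl)cc(Cl)cc1Cl | intermediate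
28 | (R)-pent-1-en-3-yl (Z)-2-methylbut-2-enoate | C=C[C@@H](CC)OC(=O)/C(C)=C\C | intermediate
29 | acrylic acid | C=CC(=O)O | starting material
30 | (2E,4R)-4-{[(2Z)-2-methylbut-2-enoyl]oxy}hex-2-enoic acid | OC(=O)/C=C/[C@@H](CC)OC(=O)/C(C)=C\C | intermediate
31 | mixed anhydride of 30 with 2,4,6-trichlorobenzoic acid (not isolated) | O=C(OC(=O)/C=C/[C@@H](CC)OC(=O)/C(C)=C\C)c1c(Cl)cc(Cl)cc1Cl | intermediate
32 | 9β-(tert-butyldimethylsilyloxy)-7αH,10βH-eremophil-11-en-8-on-3α-yl (2E,4R)-4-{[(2Z)-2-methylbut-2-enoyl]oxy}hex-2-enoate | C=C(C)[C@H]1C[C@@]2(C)[C@H](CC[C@@H](OC(=O)/C=C/[C@@H](CC)OC(=O)/C(C)=C\C)[C@@H]2C)[C@@H](O[Si](C)(C)C(C)(C)C)C1=O | intermediate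
33 | 3α-{(2E,4R)-4-[(2Z)-2-methylbut-2-enoyloxy]hex-2-enoyloxy}-9β-hydroxy-7αH,10βH-eremophil-11-en-8-one, (3R,4R,5R,7R,9R,10S) | C=C(C)[C@H]1C[C@@]2(C)[C@H](CC[C@@H](OC(=O)/C=C/[C@@H](CC)OC(=O)/C(C)=C\C)[C@@H]2C)[C@@H](O)C1=O | target

Total step count: 21
Longest linear sequence: 18 steps (steps 1–16, then 20 and 21)

Steps most likely to fail

Step 10. The alkenylboronate is only a weakly activated dienophile. At the temperature it needs, a suprafacial [1,5]-hydrogen shift from C4 to C8 within the seven-membered diene, or bimolecular addition, may overtake the cycloaddition; reversed regiochemistry (C10 to C8) is the second concern. The fallback sets out from iodide 13 and uses a carbonyl-activated dienophile, with the C9 oxygen brought in afterwards by radical decarboxylation. Methoxycarbonylation of 13 (PdCl2(PPh3)2, CO, MeOH, Et3N, DMF, 60 °C) should give the methyl (E)-enoate lactone F1. Enol silylation as in step 10 gives the silyl ketene acetal F2, which should cyclise below 80 °C to the ester cycloadduct F3 with the same tether-imposed configuration (ester endo, 9β). Neutral ester cleavage (Me3SnOH, 1,2-dichloroethane, 80 °C) gives the acid F4. Its Barton ester F5 (N-hydroxypyridine-2-thione, DCC) is photolysed under O2 with t-BuSH and the hydroperoxide reduced with PPh3; capture of the C9 radical on the open face syn to the C6=C7 bridge should give alcohol 17, where the route is rejoined.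

Step 16. The copper dienolate may be protonated at C12 instead of C7, which drifts to the conjugated isopropylidene ketone, or on the wrong face of C7. The fallback separates the reduction from the protonation. From 22, 1,4-hydrosilylation (RhCl(PPh3)3, Et3SiH, benzene, 50 °C; the C3 hydroxyl is silylated in the same pot) gives the bis(triethylsilyl) dienol ether F6. Buffered fluoride at −78 °C (TBAF, AcOH, THF) cleaves the enol silyl ether with kinetic protonation at C7 to the C3 triethylsilyl ether ketone F7. PPTS in MeOH then releases the C3 hydroxyl and the route is rejoined at 23.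

Step 20. Acylation of the hindered C3 hydroxyl may be slow, so that base-induced Z-to-E isomerisation of the angelate or conjugate addition of DMAP to the activated enoate competes. The fallback builds the enoate on the core. From 23, acryloyl chloride and Et3N (CH2Cl2, 0 °C) give the C3 acrylate F8. Cross-metathesis of F8 with allylic angelate 28 (RuCl2(=CH-C6H4-2-OiPr)(H2IMes), second-generation Hoveyda–Grubbs catalyst, CH2Cl2, 40 °C; the 1,1-disubstituted isopropenyl group is a slow partner) should give 32 directly, where the route is rejoined.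

Further compounds
F1 | step 10 | methyl (E)-5-[(6R,7R)-5,6-dimethyl-2-oxo-2,3,6,7-tetrahydrooxepin-7-yl]pent-2-enoate | COC(=O)/C=C/CC[C@H]1OC(=O)C/C=C(C)\[C@H]1C
F2 | step 10 | tert-butyldimethylsilyl ketene acetal of F1 (2-silyloxy-6,7-dihydrooxepine) | COC(=O)/C=C/CC[C@H]1OC(O[Si](C)(C)C(C)(C)C)=C/C=C(C)\[C@H]1C
F3 | step 10 | methyl 8β-(tert-butyldimethylsilyloxy)-3α,8α-epoxy-11,12,13-trinor-10βH-eremophil-6-ene-9β-carboxylate | C1=C[C@@]2(C)[C@H](CC[C@@H](O3)[C@@H]2C)[C@@H](C(=O)OC)[C@@]13O[Si](C)(C)C(C)(C)C
F4 | step 10 | 8β-(tert-butyldimethylsilyloxy)-3α,8α-epoxy-11,12,13-trinor-10βH-eremophil-6-ene-9β-carboxylic acid | C1=C[C@@]2(C)[C@H](CC[C@@H](O3)[C@@H]2C)[C@@H](C(=O)O)[C@@]13O[Si](C)(C)C(C)(C)C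
F5 | step 10 | 2-thioxopyridin-1(2H)-yl ester (Barton ester) of F4 | C1=C[C@@]2(C)[C@H](CC[C@@H](O3)[C@@H]2C)[C@@H](C(=O)ON4C=CC=CC4=S)[C@@]13O[Si](C)(C)C(C)(C)C
F6 | step 16 | 9β-(tert-butyldimethylsilyloxy)-3α,8-bis(triethylsilyloxy)-10βH-eremophila-7,11-diene | C=C(C)C1C[C@@]2(C)[C@H](CC[C@@H](O[Si](CC)(CC)CC)[C@@H]2C)[C@@H](O[Si](C)(C)C(C)(C)C)C=1O[Si](CC)(CC)CC
F7 | step 16 | 9β-(tert-butyldimethylsilyloxy)-3α-(triethylsilyloxy)-7αH,10βH-eremophil-11-en-8-one | C=C(C)[C@H]1C[C@@]2(C)[C@H](CC[C@@H](O[Si](CC)(CC)CC)[C@@H]2C)[C@@H](O[Si](C)(C)C(C)(C)C)C1=O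
F8 | step 20 | 9β-(tert-butyldimethylsilyloxy)-7αH,10βH-eremophil-11-en-8-on-3α-yl acrylate | C=C(C)[C@H]1C[C@@]2(C)[C@H](CC[C@@H](OC(=O)C=C)[C@@H]2C)[C@@H](O[Si](C)(C)C(C)(C)C)C1=O
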